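Ring atoms (elemane numbering): C10 quaternary (Me, vinyl), C9 CH2, C8 acyloxy carbon, C7 and C6 lactone-fusion carbons (C6 bears the lactone oxygen), C5 carries the hydroxypropenyl group. The cyclohexane is cut into C9–C10–C5, with C10 set by iridium catalysis, and C8–C7–C6, a masked 2-substituted malondialdehyde exploiting the 1,3-dioxygenation at C6 and C8. In one flask a formal (3+3) annulation joins them: an alkyltitanium at C9 adds to the free aldehyde (C9–C8), then TMSOTf ionises the acetal and the trisubstituted alkene closes the ring by oxonium-ene reaction (C5–C6), setting C8, C6 and C5. Precursors: an acyclic iodo-diene and an acyclic acetal aldehyde.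

Key step: step 12

Assumption: in step 1 the (S)-configured bisphosphine is taken to give the (2R,3R)-diol 3 (carbinol anti to the hydroxymethyl group); should the catalyst show the opposite sense, its enantiomer is used.
Convention: C11 is the lactone CH(CH3) carbon and C12 the lactone carbonyl carbon; PMB = 4-methoxybenzyl, TBS = tert-butyldimethylsilyl, DTBMP = 2,6-di-tert-butyl-4-methylpyridine.

**Fragment A (C9–C10–C5)**

Step 1
Reactants: 1 2-methylpropan-1-ol; 2 2-ethenyl-2-methyloxirane (racemic)
Product: 3 (2R,3R)-2-ethenyl-2,4-dimethylpentane-1,3-diol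
Conditions: Ir(η3-C3H5)[(S)-Tol-BINAP](C,O-4-cyano-3-nitrobenzoate) (5 mol %), K3PO4 (5 mol %), THF, 60 °C
Reagents that add atoms: none
Why: Redox-neutral iridium-catalysed tert-(hydroxy)prenylation (transfer-hydrogenative carbonyl allylation), in which the alcohol is dehydrogenated to the aldehyde, the vinyl epoxide is ionised to a π-allyliridium species that adds through its tertiary terminus in a chair transition state, and the chiral bisphosphine sets the quaternary C10 centre while both epoxide enantiomers converge through the π-allyl.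

Step 2
Reactants: 3 (2R,3R)-2-ethenyl-2,4-dimethylpentane-1,3-diol
Product: 4 (3S,4R)-3-(iodomethyl)-3,5-dimethylhex-1-en-4-ol
Conditions: PPh3, imidazole, I2, toluene/MeCN, 0 → 60 °C
Reagents that add atoms: iodine, II
Why: Appel-type (Garegg–Samuelsson) iodination should occur only at the primary hydroxyl, because the secondary carbinol lies between a quaternary carbon and an isopropyl group; no stereocentre is touched.

Step 3
Reactants: 4 (3S,4R)-3-(iodomethyl)-3,5-dimethylhex-1-en-4-ol
Product: 5 (3S)-3-(iodomethyl)-3,5-dimethylhexa-1,4-diene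
Conditions: Burgess reagent (MeO2CN−SO2N+Et3), toluene, 60 °C
Reagents that add atoms: none
Why: Burgess dehydration by syn-elimination of the sulfamate can only take the isopropyl methine hydrogen, since C10 bears none, so the trisubstituted alkene forms and the carbinol stereocentre is removed.

**Fragment B (C8–C7–C6 with C11, C12)**

Step 4
Reactants: 6 3-[(tert-butyldimethylsilyl)oxy]propanal; 7 (E)-1-nitroprop-1-ene
Product: 8 (2R,3S)-2-{[(tert-butyldimethylsilyl)oxy]methyl}-3-methyl-4-nitrobutanal
Conditions: (R)-α,α-diphenylprolinol trimethylsilyl ether (10 mol %), PhCO2H (10 mol %), toluene, 0 °C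
Reagents that add atoms: none
Why: Enamine-catalysed Michael addition of an aldehyde to a nitroalkene, in which the (E)-enamine attacks through an acyclic synclinal transition state on the face away from the diarylsilyloxymethyl group, setting C7 and C11 in the syn relationship.

Step 5
Reactants: 8 (2R,3S)-2-{[(tert-butyldimethylsilyl)oxy]methyl}-3-methyl-4-nitrobutanal
Product: 9 tert-butyl{[(2R,3S)-2-{bis[(4-methoxybenzyl)oxy]methyl}-3-methyl-4-nitrobutyl]oxy}dimethylsilane
Conditions: 4-MeOC6H4CH2OSiMe3 (2.5 equiv), TMSOTf (5 mol %), CH2Cl2, −78 °C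
Reagents that add atoms: (4-methoxybenzyloxy)trimethylsilane, COc1ccc(CO[Si](C)(C)C)cc1
Why: Acetalisation with a silyl ether under TMSOTf catalysis at −78 °C is non-epimerising and turns the aldehyde (future C6) into the bis-PMB acetal that later serves as the oxocarbenium precursor.

Step 6
Reactants: 9 tert-butyl{[(2R,3S)-2-{bis[(4-methoxybenzyl)oxy]methyl}-3-methyl-4-nitrobutyl]oxy}dimethylsilane
Product: 10 (2S,3R)-3-{[(tert-butyldimethylsilyl)oxy]methyl}-4,4-bis[(4-methoxybenzyl)oxy]-2-methylbutanoic acid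
Conditions: NaNO2 (3 equiv), AcOH (10 equiv), DMSO, 35 °C
Reagents that add atoms: water, O
Why: Nitrite/acetic acid oxidation of a primary nitroalkane to the carboxylic acid (via the nitrolic acid and the nitrile oxide) should proceed without epimerising the adjacent C11 centre, under conditions mild enough for the acetal and the silyl ether.

Step 7
Reactants: 10 (2S,3R)-3-{[(tert-butyldimethylsilyl)oxy]methyl}-4,4-bis[(4-methoxybenzyl)oxy]-2-methylbutanoic acid
Product: 11 methyl (2S,3R)-3-{[(tert-butyldimethylsilyl)oxy]methyl}-4,4-bis[(4-methoxybenzyl)oxy]-2-methylbutanoate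
Conditions: MeI, K2CO3, DMF, 0 °C → rt
Reagents that add atoms: iodomethane, CI
Why: O-Alkylation of the carboxylate (SN2 on MeI) gives a methyl ester, which is inert to the organotitanium reagent and, unlike a tert-butyl ester, cannot fragment when the oxocarbenium ion is generated later.

Step 8
Reactants: 11 methyl (2S,3R)-3-{[(tert-butyldimethylsilyl)oxy]methyl}-4,4-bis[(4-methoxybenzyl)oxy]-2-methylbutanoate
Product: 12 methyl (2S,3R)-3-(hydroxymethyl)-4,4-bis[(4-methoxybenzyl)oxy]-2-methylbutanoate
Conditions: HF·pyridine, pyridine, THF, 0 °C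
Reagents that add atoms: none
Why: Buffered fluoride cleaves the primary silyl ether under non-basic conditions, which should spare the acetal and avoid lactonisation of the γ-hydroxy ester; the alcohol is carried on at once.

Step 9
Reactants: 12 methyl (2S,3R)-3-(hydroxymethyl)-4,4-bis[(4-methoxybenzyl)oxy]-2-methylbutanoate
Product: 13 methyl (2S,3R)-3-formyl-4,4-bis[(4-methoxybenzyl)oxy]-2-methylbutanoate
Conditions: Dess–Martin periodinane, CH2Cl2, 0 °C; used crude
Reagents that add atoms: none
Why: Dess–Martin oxidation gives the aldehyde (future C8) under near-neutral conditions that should not epimerise the α-centre C7.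

**Side-chain acid**

Step 10
Reactants: 14 methyl (R)-3-hydroxy-2-methylpropanoate
Product: 15 methyl (R)-3-[(tert-butyldimethylsilyl)oxy]-2-methylpropanoate
Conditions: TBSCl, imidazole, DMF, rt
Reagents that add atoms: tert-butyl(chloro)dimethylsilane, CC(C)(C)[Si](C)(C)Cl
Why: Imidazole-mediated silylation protects the primary alcohol of the Roche ester, whose stereocentre is bought.

Step 11
Reactants: 15 methyl (R)-3-[(tert-butyldimethylsilyl)oxy]-2-methylpropanoate
Product: 16 (R)-3-[(tert-butyldimethylsilyl)oxy]-2-methylpropanoic acid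
Conditions: LiOH·H2O, THF/MeOH/H2O, 0 °C; then 1 M HCl to pH 3
Reagents that add atoms: lithium hydroxide, [Li+].[OH-]
Why: Saponification at 0 °C is mild enough to keep the α-stereocentre and the silyl ether.

**Union and end game**

Step 12
Reactants: 5 (3S)-3-(iodomethyl)-3,5-dimethylhexa-1,4-diene; 13 methyl (2S,3R)-3-formyl-4,4-bis[(4-methoxybenzyl)oxy]-2-methylbutanoate
Product: 21 methyl (2S)-2-[(1R,2R,3S,4S,6S)-4-ethenyl-6-hydroxy-2-[(4-methoxybenzyl)oxy]-4-methyl-3-(prop-1-en-2-yl)cyclohexyl]propanoate, via alkyllithium 17 (not isolated), via alkyltitanium triisopropoxide 18 (not isolated), via open-chain titanium alkoxide 19 (not isolated), via cyclised trimethylsilyl ether 20 (not isolated)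
Conditions: t-BuLi (2.1 equiv), Et2O/pentane, −78 °C; ClTi(OiPr)3, −78 → −40 °C; 13, −78 → 0 °C; then CH2Cl2, DTBMP, TMSOTf (2.5 equiv), −78 °C; 1 M HCl/THF work-up
Reagents that add atoms: none
Why: Iodine–lithium exchange and transmetalation give a neopentyl-type alkyltitanium (no β-hydrogen) that adds chemoselectively to the aldehyde of 13 to form C9–C8, after which TMSOTf silylates the alkoxide and ionises the bis-PMB acetal, and the trisubstituted alkene attacks the oxocarbenium ion through C5 with loss of a methyl proton (oxonium-ene/Prins cyclisation) to form C5–C6; the closest known reaction types are Felkin–Anh-selective additions of RTi(OiPr)3 to α-branched aldehydes and the acid-induced cyclisation of citronellal and its acetals to isopulegol derivatives. The cyclohexane closes in the 6-exo mode, only the proximal alkene carbon entering the ring while the tertiary cation stays exocyclic. C8 is controlled by the C7 stereocentre, the non-chelating titanium reagent attacking anti to the bis(alkoxy)methyl group (the bulkiest and most electron-poor α-substituent), whereas C6 and C5 are controlled by a chair transition state in which the C7 side chain, the C8 silyloxy group, the oxocarbenium oxygen and the reacting alkene are all equatorial, so that O6 ends trans to C11 and the propenyl group trans to O6, the fixed C10 configuration of 5 then placing its methyl group axial. The step needs 1,2-addition without chelation control and without ester attack, which the triisopropoxytitanium reagent should secure, and ring closure through the trisubstituted alkene and not the vinyl group, which is secured because only the former leads to a tertiary cation.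

Step 13
Reactants: 21 methyl (2S)-2-[(1R,2R,3S,4S,6S)-4-ethenyl-6-hydroxy-2-[(4-methoxybenzyl)oxy]-4-methyl-3-(prop-1-en-2-yl)cyclohexyl]propanoate; 16 (R)-3-[(tert-butyldimethylsilyl)oxy]-2-methylpropanoic acid
Product: 22 methyl (2S)-2-[(1R,2R,3S,4S,6S)-6-{[(2R)-3-{[tert-butyl(dimethyl)silyl]oxy}-2-methylpropanoyl]oxy}-4-ethenyl-2-[(4-methoxybenzyl)oxy]-4-methyl-3-(prop-1-en-2-yl)cyclohexyl]propanoate
Conditions: DCC, DMAP (cat.), CH2Cl2, 0 °C → rt
Reagents that add atoms: none
Why: Steglich esterification acylates the equatorial C8 hydroxyl, and lactonisation onto the methyl ester should not compete because it would give a strained trans-fused lactone that forms only under acid catalysis.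

Step 14
Reactants: 22 methyl (2S)-2-[(1R,2R,3S,4S,6S)-6-{[(2R)-3-{[tert-butyl(dimethyl)silyl]oxy}-2-methylpropanoyl]oxy}-4-ethenyl-2-[(4-methoxybenzyl)oxy]-4-methyl-3-(prop-1-en-2-yl)cyclohexyl]propanoate
Product: 23 methyl (2S)-2-[(1R,2R,3R,4S,6S)-6-{[(2R)-3-{[tert-butyl(dimethyl)silyl]oxy}-2-methylpropanoyl]oxy}-4-ethenyl-3-(3-hydroxyprop-1-en-2-yl)-2-[(4-methoxybenzyl)oxy]-4-methylcyclohexyl]propanoate
Conditions: SeO2 (0.5 equiv), t-BuOOH (2 equiv), CH2Cl2, rt
Reagents that add atoms: selenium dioxide, O=[Se]=O (oxygen carrier); tert-butyl hydroperoxide, CC(C)(C)OO (terminal oxidant)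
Why: SeO2 allylic hydroxylation (ene reaction then [2,3]-sigmatropic shift) should oxidise the methyl group of the 1,1-disubstituted alkene, since the vinyl group has no allylic hydrogen and the ring methine C5–H is shielded by the quaternary C10 and the C6 substituent.

Step 15
Reactants: 23 methyl (2S)-2-[(1R,2R,3R,4S,6S)-6-{[(2R)-3-{[tert-butyl(dimethyl)silyl]oxy}-2-methylpropanoyl]oxy}-4-ethenyl-3-(3-hydroxyprop-1-en-2-yl)-2-[(4-methoxybenzyl)oxy]-4-methylcyclohexyl]propanoate
Product: 24 (3S,3aR,4S,6S,7R,7aR)-6-ethenyl-7-(3-hydroxyprop-1-en-2-yl)-3,6-dimethyl-2-oxooctahydro-1-benzofuran-4-yl (2R)-3-hydroxy-2-methylpropanoate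
Conditions: TFA/CH2Cl2 (1:4), anisole, H2O (2 equiv), 0 °C → rt; then TsOH·H2O (cat.), toluene, 50 °C
Reagents that add atoms: none
Why: Acidolysis removes the PMB ether (cation trapped by anisole) and the silyl ether, and the liberated equatorial C6 hydroxyl lactonises onto the C12 methyl ester by acid-catalysed transesterification to the trans-fused γ-lactone, C8 being already acylated so that only the 6,12-lactone can form.

**Compound list**

1 | 2-methylpropan-1-ol | CC(C)CO | starting material
2 | 2-ethenyl-2-methyloxirane (racemic) | C=CC1(C)CO1 | starting material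
3 | (2R,3R)-2-ethenyl-2,4-dimethylpentane-1,3-diol | C=C[C@]([C@H](O)C(C)C)(C)CO | intermediate
4 | (3S,4R)-3-(iodomethyl)-3,5-dimethylhex-1-en-4-ol | C=C[C@]([C@H](O)C(C)C)(C)CI | intermediate
5 | (3S)-3-(iodomethyl)-3,5-dimethylhexa-1,4-diene | C=C[C@](C=C(C)C)(C)CI | intermediate
6 | 3-[(tert-butyldimethylsilyl)oxy]propanal | O=CCCO[Si](C)(C)C(C)(C)C | starting material
7 | (E)-1-nitroprop-1-ene | C/C=C/[N+](=O)[O-] | starting material
8 | (2R,3S)-2-{[(tert-butyldimethylsilyl)oxy]methyl}-3-methyl-4-nitrobutanal | O=C[C@@H](CO[Si](C)(C)C(C)(C)C)[C@H](C)C[N+](=O)[O-] | intermediate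
9 | tert-butyl{[(2R,3S)-2-{bis[(4-methoxybenzyl)oxy]methyl}-3-methyl-4-nitrobutyl]oxy}dimethylsilane | COc1ccc(COC(OCc2ccc(OC)cc2)[C@@H](CO[Si](C)(C)C(C)(C)C)[C@H](C)C[N+](=O)[O-])cc1 | intermediate
10 | (2S,3R)-3-{[(tert-butyldimethylsilyl)oxy]methyl}-4,4-bis[(4-methoxybenzyl)oxy]-2-methylbutanoic acid | COc1ccc(COC(OCc2ccc(OC)cc2)[C@@H](CO[Si](C)(C)C(C)(C)C)[C@H](C)C(=O)O)cc1 | intermediate
11 | methyl (2S,3R)-3-{[(tert-butyldimethylsilyl)oxy]methyl}-4,4-bis[(4-methoxybenzyl)oxy]-2-methylbutanoate | COc1ccc(COC(OCc2ccc(OC)cc2)[C@@H](CO[Si](C)(C)C(C)(C)C)[C@H](C)C(=O)OC)cc1 | intermediate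
12 | methyl (2S,3R)-3-(hydroxymethyl)-4,4-bis[(4-methoxybenzyl)oxy]-2-methylbutanoate | COc1ccc(COC(OCc2ccc(OC)cc2)[C@@H](CO)[C@H](C)C(=O)OC)cc1 | intermediate
13 | methyl (2S,3R)-3-formyl-4,4-bis[(4-methoxybenzyl)oxy]-2-methylbutanoate | COc1ccc(COC(OCc2ccc(OC)cc2)[C@@H](C=O)[C@H](C)C(=O)OC)cc1 | intermediate
14 | methyl (R)-3-hydroxy-2-methylpropanoate | COC(=O)[C@H](C)CO | starting material
15 | methyl (R)-3-[(tert-butyldimethylsilyl)oxy]-2-methylpropanoate | COC(=O)[C@H](C)CO[Si](C)(C)C(C)(C)C | intermediate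
16 | (R)-3-[(tert-butyldimethylsilyl)oxy]-2-methylpropanoic acid | OC(=O)[C@H](C)CO[Si](C)(C)C(C)(C)C | intermediate
17 | [(2S)-2-ethenyl-2,4-dimethylpent-3-en-1-yl]lithium | C=C[C@](C=C(C)C)(C)C[Li] | intermediate
18 | [(2S)-2-ethenyl-2,4-dimethylpent-3-en-1-yl]tris(propan-2-olato)titanium | C=C[C@](C=C(C)C)(C)C[Ti](OC(C)C)(OC(C)C)OC(C)C | intermediate
19 | open-chain adduct of 18 and 13, the C8–O–Ti(OiPr)3 alkoxide of the (8S)-carbinol | C=C[C@](C)(C[C@H](O[Ti](OC(C)C)(OC(C)C)OC(C)C)[C@@H]([C@H](C)C(=O)OC)C(OCc1ccc(OC)cc1)OCc1ccc(OC)cc1)C=C(C)C | intermediate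
20 | trimethylsilyl ether of 21 (silylated at the ring hydroxyl) | C=C[C@]1(C)C[C@H](O[Si](C)(C)C)[C@@H]([C@H](C)C(=O)OC)[C@H](OCc2ccc(OC)cc2)[C@H]1C(C)=C | intermediate
21 | methyl (2S)-2-[(1R,2R,3S,4S,6S)-4-ethenyl-6-hydroxy-2-[(4-methoxybenzyl)oxy]-4-methyl-3-(prop-1-en-2-yl)cyclohexyl]propanoate | C=C[C@]1(C)C[C@H](O)[C@@H]([C@H](C)C(=O)OC)[C@H](OCc2ccc(OC)cc2)[C@H]1C(C)=C | intermediate
22 | methyl (2S)-2-[(1R,2R,3S,4S,6S)-6-{[(2R)-3-{[tert-butyl(dimethyl)silyl]oxy}-2-methylpropanoyl]oxy}-4-ethenyl-2-[(4-methoxybenzyl)oxy]-4-methyl-3-(prop-1-en-2-yl)cyclohexyl]propanoate | C=C[C@]1(C)C[C@H](OC(=O)[C@H](C)CO[Si](C)(C)C(C)(C)C)[C@@H]([C@H](C)C(=O)OC)[C@H](OCc2ccc(OC)cc2)[C@H]1C(C)=C | intermediate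
23 | methyl (2S)-2-[(1R,2R,3R,4S,6S)-6-{[(2R)-3-{[tert-butyl(dimethyl)silyl]oxy}-2-methylpropanoyl]oxy}-4-ethenyl-3-(3-hydroxyprop-1-en-2-yl)-2-[(4-methoxybenzyl)oxy]-4-methylcyclohexyl]propanoate | C=C[C@]1(C)C[C@H](OC(=O)[C@H](C)CO[Si](C)(C)C(C)(C)C)[C@@H]([C@H](C)C(=O)OC)[C@H](OCc2ccc(OC)cc2)[C@H]1C(=C)CO | intermediate
24 | (3S,3aR,4S,6S,7R,7aR)-6-ethenyl-7-(3-hydroxyprop-1-en-2-yl)-3,6-dimethyl-2-oxooctahydro-1-benzofuran-4-yl (2R)-3-hydroxy-2-methylpropanoate | C=C[C@]1(C)C[C@H](OC(=O)[C@H](C)CO)[C@@H]2[C@H](OC(=O)[C@H]2C)[C@H]1C(=C)CO | target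

Total step count: 15. Longest linear sequence: 10 steps (steps 4–9, then 12–15).

**Steps most likely to fail**

Step 12. The facial preference in the aldehyde addition may erode if titanium is chelated by the acetal oxygens; the acetal may ionise or eliminate too early; the tertiary cation may lose its proton towards the tetrasubstituted alkene. The fallback sets out from 5 and 13 and comes back at 21; it separates the two bond formations and puts C8 under catalyst control. Iodide 5 is converted with t-BuLi and then ZnBr2 into bis[(2S)-2-ethenyl-2,4-dimethylpent-3-en-1-yl]zinc F1. F1 is added to 13 in the presence of Ti(OiPr)4 and catalytic (1R,2R)-N,N'-cyclohexane-1,2-diylbis(trifluoromethanesulfonamide), which is expected to deliver the 8S carbinol methyl (2S,3R)-3-[(1S,3S)-3-ethenyl-1-hydroxy-3,5-dimethylhex-4-en-1-yl]-4,4-bis[(4-methoxybenzyl)oxy]-2-methylbutanoate F2. After isolation, F2 is cyclised in a separate operation with TMSOTf and DTBMP in CH2Cl2 at −78 °C, and acidic work-up gives 21.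

Step 14. Oxidation may occur at the ring methine C5–H, or the allylic alcohol may be over-oxidised to the enal. The fallback sets out from 22 and comes back at 23. mCPBA (NaHCO3, CH2Cl2, 0 °C) should epoxidise the 1,1-disubstituted alkene in preference to the vinyl group, giving the 2-methyloxiran-2-yl analogue of 22 (both epimers at the new oxirane carbon) F3. Diethylaluminium 2,2,6,6-tetramethylpiperidide in toluene at 0 °C then isomerises the epoxide to the allylic alcohol 23 by removing a hydrogen from the unhindered methyl group.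

Step 3. The neopentylic, homoallylic sulfamate may ionise and undergo a 1,2-shift or cyclopropylcarbinyl rearrangement instead of syn-elimination. The fallback sets out from 4 and comes back at 5. Dess–Martin oxidation gives (3S)-3-(iodomethyl)-3,5-dimethylhex-1-en-4-one F4, which can enolise only towards the isopropyl group. KN(SiMe3)2 and PhNTf2 in THF at −78 °C convert it into (3S)-3-(iodomethyl)-3,5-dimethylhexa-1,4-dien-4-yl trifluoromethanesulfonate F5. Reduction with HCO2H/Bu3N catalysed by Pd(OAc)2/PPh3 in DMF replaces the triflate by hydrogen and gives 5; the neopentyl-type iodide should be slow to react with the palladium catalyst.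

Further compounds
F1 | step 12 | bis[(2S)-2-ethenyl-2,4-dimethylpent-3-en-1-yl]zinc | C=C[C@](C=C(C)C)(C)C[Zn]C[C@@](C)(C=C)C=C(C)C
F2 | step 12 | methyl (2S,3R)-3-[(1S,3S)-3-ethenyl-1-hydroxy-3,5-dimethylhex-4-en-1-yl]-4,4-bis[(4-methoxybenzyl)oxy]-2-methylbutanoate | C=C[C@](C)(C[C@H](O)[C@@H]([C@H](C)C(=O)OC)C(OCc1ccc(OC)cc1)OCc1ccc(OC)cc1)C=C(C)C
F3 | step 14 | 2-methyloxiran-2-yl analogue of 22 (epoxide of the prop-1-en-2-yl group, both epimers at the new oxirane carbon) | C=C[C@]1(C)C[C@H](OC(=O)[C@H](C)CO[Si](C)(C)C(C)(C)C)[C@@H]([C@H](C)C(=O)OC)[C@H](OCc2ccc(OC)cc2)[C@H]1C1(C)CO1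
F4 | step 3 | (3S)-3-(iodomethyl)-3,5-dimethylhex-1-en-4-one | C=C[C@](C(=O)C(C)C)(C)CI
F5 | step 3 | (3S)-3-(iodomethyl)-3,5-dimethylhexa-1,4-dien-4-yl trifluoromethanesulfonate | C=C[C@](C(OS(=O)(=O)C(F)(F)F)=C(C)C)(C)CI
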